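## Analysis of the target

The target is (4S,5R,10R)-11,14-dihydroxy-12-methoxy-7-oxoabieta-8,11,13-trien-19,20-olide. Abietane numbering is used for all atoms below; systematic names of intermediates keep their own locants.

- Ring C is a fully substituted benzene (C11 OH, C12 OMe, C13 isopropyl, C14 OH). Ring B carries the aryl ketone C7. Ring A is a cyclohexane.
- A δ-lactone (carbonyl C19 on C4, oxygen on C20, C20 on C10) spans C4 and C10. Ring A and the lactone together form a 2-oxabicyclo[3.3.1]nonan-3-one with bridgeheads C4 and C10 and C5 as the one-carbon bridge.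
- The three stereocentres are contiguous, and the quaternary carbons C4 and C10 flank C5. The lactone forces C19 and C20 to be cis, so C4 follows from C10. The only further element is H-5 trans to C20 (trans A/B).
- Sensitive groups: the para-hydroquinone (air oxidation, so it is carried as methyl ethers), the enolisable C6 and the lactone.
- The difficulty is two quaternary carbons in a 1,3-relationship, one of them benzylic on a hexasubstituted arene, plus the configuration of C5 between them.
- The strategy rests on one feature: C4 is alpha to the lactone carbonyl C19 and C5 is beta to the ketone C7. Cutting C4–C5 opens ring A and the lactone together and leaves an eight-membered lactone (C10–C1–C2–C3–C4–C19–O–C20) spiro-fused at C10 to a naphthalen-1(4H)-one.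

## Retrosynthetic reasoning

**28 to 26 (ring C oxidation state).** The hydroquinone is unmasked last, by two-electron reduction of quinone 27, which comes from oxidative demethylation of the 11,12,14-trimethoxy arene 26. Only the para pair C11/C14 can give a para-quinone, so the C12 methyl ether survives and ring C needs no other protecting group.

**26 to 25 (C2=C3).** The C2–C3 single bond is traced to the alkene of 25. That alkene is the trace of the ring closure of the medium ring and makes H-4 allylic as well as alpha to the ester.

**25 to 22 (C4–C5, key disconnection).** Cutting C4–C5 removes two rings, one skeletal bond and two stereocentres, and leaves spiro lactone 22 with C10 as its only controlling stereocentre. Forward, dienolate 23 has to add through C4 to C5 of the enone. No other bond of the bicycle is flanked by a donor and an acceptor in this way.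

**22 to 21 (C2=C3 of the eight-membered ring).** The cis alkene is cut by ring-closing metathesis to the diene ester 21. Both olefins are terminal, and the spiro quaternary carbon favours closure.

**21 to 19 and 20 (C19–O).** An ester bond between the neopentyl alcohol 19 and racemic acid 20. The configuration at C4 of 20 is irrelevant, because it is erased in 23.

**19 to 15 (oxidation level of ring B and C20).** The C5=C6 bond is introduced by dehydrogenation of tetralone 15 (giving 17). C20 is taken from the ester to the alcohol level through diol 18 and reoxidation of C7. The alkene is installed only after C10 is quaternary; before that the ring would aromatise to a naphthol.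

**15 to 12 and 13 (C10–C1).** The allyl group is put on by alkylation of enolate 14. H-10 of 12 is alpha to the ester, benzylic and conjugated through the arene with the C7 ketone, so it is the most acidic hydrogen. The ester is that of the chiral alcohol 7, which biases the enolate faces, makes the two C10 epimers separable diastereomers and is lost when C20 is reduced.

**12 to 10 (C9–C10).** Ring B is closed by intramolecular arylation of the ester enolate with the aryl iodide 11. The iodine enters 10 at the only free ring position.

**10 to 5 and 8 (C7–C8).** Friedel–Crafts acylation of arene 5 with the acid chloride 9 of hemiester 8 (from 6 and 7). C8 is para to the C12 methoxy group and ortho to the C14 methoxy group. This innate preference fixes the order: acyl carbon first, C10 second.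

**5 to 1 and 2 (isopropyl group).** The hydrogen between two methoxy groups of 1 is the most acidic, so lithiation to 3, addition to 2 and deoxygenation of 4 place the isopropyl group at C13 unambiguously.

## Alternatives that were turned down

**Alternative 1:** Ring B is cut at C7–C8 and C9–C10. Ring C arrives as quinone A2 and ring A as the vinylcyclohexene A3. Forward, a chiral Lewis acid would activate A2, its unsubstituted C8=C9 edge would add to the diene C7=C6–C5=C10 of A3, and enolisation would give hydroquinone A1.
- For: it is convergent, ring C comes in with the final C11/C14 oxygens, and C10 is set by the catalyst in the step that makes ring B. On convergence and on the state of ring C it is stronger than the chosen route.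
- Against: C10 is a fully substituted diene terminus. One of its substituents is always cis on the diene, which hinders the s-cis conformer and the approach to C9 at the very carbon that must become quaternary. The regiochemistry depends on which quinone carbonyl the Lewis acid binds.
- A1 is far from the target: C7 must be oxidised, C5=C6 reduced with control of C5, the silyl ether removed and lactonised, and the second C4 ester reduced to a methyl group. That is about seven further operations.
- The chosen strategy gives up convergence. In return C4 arrives with its methyl group and C7 as the ketone, and three steps follow the key step.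

**Alternative 2:** Ring A is cut at C5–C10 and C3–C4. Forward, heating the ten-membered benzo-fused lactone A5 would add its (Z)-enoate C4=C5 across the diene C10=C1–C2=C3 and give A4.
- For: two bonds, three rings and three stereocentres form in one step. The suprafacial addition relays the enoate geometry into the C4/C5 relationship, so C5 relative to C4 is secured by alkene geometry. On both points it is stronger than the chosen key step, whose C5 face is its open question.
- Against: C10 of A5 is trigonal and carries both C9 and C20, so the diene terminus is 1,1-disubstituted and its s-cis form is strained. No chirality is stored at C10, so the absolute sense would have to come from the C7 silyloxy centre across a flexible ring. A5 needs a ten-membered lactonisation with a (Z)-trisubstituted enoate and a conjugated diene in place.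
- After the cycloaddition, C1=C2 must be reduced and C7 desilylated and oxidised.
- The chosen strategy forms fewer bonds in its key step, but its precursor 22 is reached by standard reactions and holds the controlling stereocentre C10 in resolved form.

**Alternative 3:** Ring C is cut at C8–C9 and C13–C14. Forward, the 2-pyrone of A7 would add to its tethered ynone, and loss of CO2 from the bridged adduct would give A6 with the aromatic ring, ring B and the C7 ketone in place.
- For: no electrophilic substitution on a crowded arene is needed, the tether fixes the regiochemistry and CO2 loss makes the step irreversible. On arene construction it is stronger than a Friedel–Crafts/arylation sequence.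
- Against: A7 must already contain ring A and the lactone with C4, C5 and C10 set. The hardest part of the molecule is moved into the precursor and not solved. A tetrasubstituted pyrone has to be attached to the quaternary C10. A6 has no C14 oxygen, so debenzylation, phenol oxidation and reduction are still needed.
- The chosen strategy builds ring C by ordinary arene chemistry and spends its key step on the bicyclic core.

Key step: step 13

## Route

Remark on the chemistry: the sense of facial shielding by the 8-phenylmenthyl ester in step 7 depends on its hand. The route is written for the enantiomer of auxiliary 7 that leads, through (1S)-15, to the (10R) series.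

Step 1
Reactants: 1 1,2,4-trimethoxybenzene; 2 acetone
Product: 4 2-(2,3,6-trimethoxyphenyl)propan-2-ol, via (2,3,6-trimethoxyphenyl)lithium 3 (not isolated)
Conditions: n-BuLi, TMEDA, THF, 0 °C; then 2, −78 °C → rt
Reagents that add atoms: none
Why: Directed ortho-lithiation removes the hydrogen flanked by two methoxy groups, the most acidic one, and the aryllithium adds to the ketone (1,2-addition).

Step 2
Reactants: 4 2-(2,3,6-trimethoxyphenyl)propan-2-ol
Product: 5 1,2,4-trimethoxy-3-(propan-2-yl)benzene
Conditions: Et3SiH, CF3CO2H, CH2Cl2, 0 °C → rt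
Reagents that add atoms: none
Why: Ionic hydrogenation: acid ionises the tertiary benzylic alcohol to a cation stabilised by two ortho methoxy groups, and the silane delivers hydride.

Step 3
Reactants: 6 glutaric anhydride; 7 5-methyl-2-(2-phenylpropan-2-yl)cyclohexan-1-ol (the 8-phenylmenthol enantiomer that delivers the drawn configuration of 15)
Product: 8 5-{[5-methyl-2-(2-phenylpropan-2-yl)cyclohexyl]oxy}-5-oxopentanoic acid
Conditions: DMAP (10 mol %), Et3N, toluene, 80 °C
Reagents that add atoms: none
Why: Nucleophile-catalysed alcoholysis of a cyclic anhydride gives the hemiester; no stereocentre is touched.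

Step 4
Reactants: 8 5-{[5-methyl-2-(2-phenylpropan-2-yl)cyclohexyl]oxy}-5-oxopentanoic acid; 5 1,2,4-trimethoxy-3-(propan-2-yl)benzene
Product: 10 5-methyl-2-(2-phenylpropan-2-yl)cyclohexyl 5-oxo-5-[2,4,5-trimethoxy-3-(propan-2-yl)phenyl]pentanoate, via hemiester acid chloride 9 (not isolated)
Conditions: (COCl)2, DMF (cat.), CH2Cl2, 0 °C → rt; then 5, SnCl4, CH2Cl2, −20 → 0 °C
Reagents that add atoms: none
Why: Friedel–Crafts acylation at C8, the free position para to one methoxy group and ortho to another; SnCl4 at low temperature should spare the aryl methyl ethers and the secondary ester.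

Step 5
Reactants: 10 5-methyl-2-(2-phenylpropan-2-yl)cyclohexyl 5-oxo-5-[2,4,5-trimethoxy-3-(propan-2-yl)phenyl]pentanoate
Product: 11 5-methyl-2-(2-phenylpropan-2-yl)cyclohexyl 5-[2-iodo-3,4,6-trimethoxy-5-(propan-2-yl)phenyl]-5-oxopentanoate
Conditions: N-iodosuccinimide, CF3CO2H (cat.), MeCN, rt
Reagents that add atoms: N-iodosuccinimide, O=C1CCC(=O)N1I
Why: Electrophilic aromatic iodination at the only remaining ring hydrogen (C9, ortho to a methoxy group); acid-activated N-iodosuccinimide should iodinate the arene faster than the ketone enolises.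

Step 6
Reactants: 11 5-methyl-2-(2-phenylpropan-2-yl)cyclohexyl 5-[2-iodo-3,4,6-trimethoxy-5-(propan-2-yl)phenyl]-5-oxopentanoate
Product: 12 5-methyl-2-(2-phenylpropan-2-yl)cyclohexyl 5,7,8-trimethoxy-4-oxo-6-(propan-2-yl)-1,2,3,4-tetrahydronaphthalene-1-carboxylate (C1 epimers)
Conditions: Pd(OAc)2 (5 mol %), P(t-Bu)3·HBF4 (10 mol %), LiN(SiMe3)2 (2.5 equiv), toluene, 25 → 60 °C
Reagents that add atoms: none
Why: Palladium-catalysed intramolecular α-arylation of an ester enolate closes ring B at C9–C10; the ketone enolate forms as well but could only close a four-membered ring, and the configuration at C10 is irrelevant because it is erased in step 7.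

Step 7
Reactants: 12 5-methyl-2-(2-phenylpropan-2-yl)cyclohexyl 5,7,8-trimethoxy-4-oxo-6-(propan-2-yl)-1,2,3,4-tetrahydronaphthalene-1-carboxylate (C1 epimers); 13 allyl bromide
Product: 15 5-methyl-2-(2-phenylpropan-2-yl)cyclohexyl (1S)-5,7,8-trimethoxy-4-oxo-1-(prop-2-en-1-yl)-6-(propan-2-yl)-1,2,3,4-tetrahydronaphthalene-1-carboxylate, via potassium ester enolate 14 (not isolated)
Conditions: KN(SiMe3)2 (1.05 equiv), THF, −78 → −40 °C; then 13, −78 → 0 °C
Reagents that add atoms: none
Why: H-10 is alpha to the ester, benzylic and conjugated through the arene with the ketone, so one equivalent of base should give the C10 anion in preference to the ketone enolate. This is a diastereoselective alkylation of a chiral ester enolate: the phenyl group of the 8-phenylmenthyl ester shields one face, and the (1S) epimer is separated from its diastereomer by chromatography or crystallisation.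

Step 8
Reactants: 15 5-methyl-2-(2-phenylpropan-2-yl)cyclohexyl (1S)-5,7,8-trimethoxy-4-oxo-1-(prop-2-en-1-yl)-6-(propan-2-yl)-1,2,3,4-tetrahydronaphthalene-1-carboxylate
Product: 17 5-methyl-2-(2-phenylpropan-2-yl)cyclohexyl (1R)-5,7,8-trimethoxy-4-oxo-1-(prop-2-en-1-yl)-6-(propan-2-yl)-1,4-dihydronaphthalene-1-carboxylate, via trimethylsilyl enol ether 16 (not isolated)
Conditions: Me3SiOTf, Et3N, CH2Cl2, 0 °C; then Pd(OAc)2 (1.1 equiv), MeCN, rt
Reagents that add atoms: none
Why: Saegusa–Ito dehydrogenation: the ketone can enolise only towards C6, and divalent palladium converts the silyl enol ether into the enone. C10 is quaternary, so the ring cannot aromatise, and the descriptor changes only because the priorities change.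

Step 9
Reactants: 17 5-methyl-2-(2-phenylpropan-2-yl)cyclohexyl (1R)-5,7,8-trimethoxy-4-oxo-1-(prop-2-en-1-yl)-6-(propan-2-yl)-1,4-dihydronaphthalene-1-carboxylate
Product: 18 (4R)-4-(hydroxymethyl)-5,6,8-trimethoxy-4-(prop-2-en-1-yl)-7-(propan-2-yl)-1,4-dihydronaphthalen-1-ol (C1 epimers)
Conditions: i-Bu2AlH (5 equiv), CH2Cl2, −78 → 0 °C; aq. KNaC4H4O6 work-up
Reagents that add atoms: none
Why: Hydride reduction takes the hindered ester to the primary alcohol and releases the auxiliary; the enone is reduced 1,2 at the same time, which is corrected in step 10. Neutral work-up avoids ionisation of the doubly activated carbinol.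

Step 10
Reactants: 18 (4R)-4-(hydroxymethyl)-5,6,8-trimethoxy-4-(prop-2-en-1-yl)-7-(propan-2-yl)-1,4-dihydronaphthalen-1-ol (C1 epimers)
Product: 19 (4R)-4-(hydroxymethyl)-5,6,8-trimethoxy-4-(prop-2-en-1-yl)-7-(propan-2-yl)naphthalen-1(4H)-one
Conditions: MnO2 (activated, excess), CH2Cl2, rt
Reagents that add atoms: none
Why: MnO2 oxidises the allylic and benzylic secondary alcohol and leaves the saturated primary alcohol untouched.

Step 11
Reactants: 19 (4R)-4-(hydroxymethyl)-5,6,8-trimethoxy-4-(prop-2-en-1-yl)-7-(propan-2-yl)naphthalen-1(4H)-one; 20 2-methylbut-3-enoic acid (racemic)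
Product: 21 [(1R)-5,7,8-trimethoxy-4-oxo-1-(prop-2-en-1-yl)-6-(propan-2-yl)-1,4-dihydronaphthalen-1-yl]methyl 2-methylbut-3-enoate (epimers at the ester alpha carbon)
Conditions: DCC, DMAP (5 mol %), CH2Cl2, 0 °C
Reagents that add atoms: none
Why: Steglich esterification of the neopentyl alcohol; low temperature and little DMAP keep the β,γ-double bond out of conjugation, and the alpha configuration of the acid does not matter.

Step 12
Reactants: 21 [(1R)-5,7,8-trimethoxy-4-oxo-1-(prop-2-en-1-yl)-6-(propan-2-yl)-1,4-dihydronaphthalen-1-yl]methyl 2-methylbut-3-enoate (epimers at the ester alpha carbon)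
Product: 22 (1R,4'Z)-5,7,8-trimethoxy-3'-methyl-6-(propan-2-yl)-3',6'-dihydro-4H-spiro[naphthalene-1,7'-oxocine]-2',4(8'H)-dione (C3' epimers)
Conditions: second-generation Grubbs catalyst RuCl2(=CHPh)(H2IMes)(PCy3) (10 mol %), 1,4-benzoquinone (10 mol %), CH2Cl2 (1 mM), 40 °C
Reagents that add atoms: none
Why: Ring-closing metathesis of two terminal olefins; the spiro quaternary carbon pre-organises the chain, the ring size enforces the cis alkene, and the electron-poor endocyclic enone should not take part.

Step 13
Reactants: 22 (1R,4'Z)-5,7,8-trimethoxy-3'-methyl-6-(propan-2-yl)-3',6'-dihydro-4H-spiro[naphthalene-1,7'-oxocine]-2',4(8'H)-dione (C3' epimers)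
Product: 25 (4S,5R,10R)-11,12,14-trimethoxy-7-oxoabieta-2,8,11,13-tetraen-19,20-olide, via potassium dienolate 23 (not isolated), via potassium C7 enolate 24 (not isolated)
Conditions: KOt-Bu (0.3 equiv), t-BuOH/THF (1:4), 5 mM, 0 → 50 °C
Reagents that add atoms: none
Why: Catalytic tert-butoxide removes H-4, which is alpha to the lactone carbonyl and allylic, to give dienolate 23; its alpha carbon C4 adds to C5 of the enone, and enolate 24 is protonated by tert-butanol, which returns the base. The closest known reaction type is the base-mediated intramolecular or transannular Michael addition of ester and lactone enolates to enones. Ring A and the δ-lactone both close in a 6-exo-trig sense at C5, with the enolate double bond exocyclic to ring A and endocyclic to the lactone; attack through the gamma carbon C2 would need a cyclobutane and is not expected. The enone has no enolisable hydrogen because C10 is quaternary, so only the lactone is deprotonated, and both C4 epimers of 22 give the same planar dienolate. C4 is controlled by C10: once both three-atom bridges tie C4 to C10 the methyl group can only be exo, so (10R) dictates (4S). C5 needs addition on the enone face that carries C20, which puts C6 over the lactone bridge and H-5 anti to C20. The two bridges are sterically alike, so kinetic discrimination is not assured; the reaction is therefore run warm enough for retro-Michael equilibration, which is expected, though not certain, to favour C6 equatorial on the carbocycle. Both tethers hold C4 near the enone plane, so ring B must pucker and the reaction may be slow; high dilution suppresses intermolecular addition.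

Step 14
Reactants: 25 (4S,5R,10R)-11,12,14-trimethoxy-7-oxoabieta-2,8,11,13-tetraen-19,20-olide
Product: 26 (4S,5R,10R)-11,12,14-trimethoxy-7-oxoabieta-8,11,13-trien-19,20-olide
Conditions: H2 (1 atm), 10% Pd/C, EtOAc, rt
Reagents that add atoms: none
Why: Heterogeneous hydrogenation of the isolated cis-disubstituted alkene; the aryl ketone and the lactone should survive at one atmosphere, and no stereocentre is formed.

Step 15
Reactants: 26 (4S,5R,10R)-11,12,14-trimethoxy-7-oxoabieta-8,11,13-trien-19,20-olide
Product: 27 (4S,5R,10R)-12-methoxy-7,11,14-trioxoabieta-8,12-dien-19,20-olide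
Conditions: (NH4)2Ce(NO3)6 (2.5 equiv), MeCN/H2O (2:1), 0 °C
Reagents that add atoms: water, O
Why: Oxidative demethylation of the para-dimethoxy pair by tetravalent cerium (electron transfer, attack of water at C11 and C14, loss of methanol); the para-quinone is the usual product from a 1,2,4-trimethoxy arene, and the C12 methyl ether is kept.

Step 16
Reactants: 27 (4S,5R,10R)-12-methoxy-7,11,14-trioxoabieta-8,12-dien-19,20-olide
Product: 28 (4S,5R,10R)-11,14-dihydroxy-12-methoxy-7-oxoabieta-8,11,13-trien-19,20-olide
Conditions: Na2S2O4, EtOAc/H2O, rt, argon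
Reagents that add atoms: none
Why: Two-electron reduction of the quinone to the hydroquinone; the C14 hydroxyl is hydrogen-bonded to the C7 ketone, and the product is handled under inert gas.

## Compound list

1 | 1,2,4-trimethoxybenzene | COc1ccc(OC)c(OC)c1 | starting material
2 | acetone | CC(C)=O | starting material
3 | (2,3,6-trimethoxyphenyl)lithium | [Li]c1c(OC)ccc(OC)c1OC | intermediate
4 | 2-(2,3,6-trimethoxyphenyl)propan-2-ol | CC(C)(O)c1c(OC)ccc(OC)c1OC | intermediate
5 | 1,2,4-trimethoxy-3-(propan-2-yl)benzene | CC(C)c1c(OC)ccc(OC)c1OC | intermediate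
6 | glutaric anhydride | O=C1CCCC(=O)O1 | starting material
7 | 5-methyl-2-(2-phenylpropan-2-yl)cyclohexan-1-ol, 8-phenylmenthol (one enantiomer; auxiliary stereocentres left unspecified in the SMILES of 7 and its derivatives) | OC1CC(C)CCC1C(C)(C)c1ccccc1 | starting material
8 | 5-{[5-methyl-2-(2-phenylpropan-2-yl)cyclohexyl]oxy}-5-oxopentanoic acid | OC(=O)CCCC(=O)OC1CC(C)CCC1C(C)(C)c1ccccc1 | intermediate
9 | 5-methyl-2-(2-phenylpropan-2-yl)cyclohexyl 5-chloro-5-oxopentanoate | ClC(=O)CCCC(=O)OC1CC(C)CCC1C(C)(C)c1ccccc1 | intermediate
10 | 5-methyl-2-(2-phenylpropan-2-yl)cyclohexyl 5-oxo-5-[2,4,5-trimethoxy-3-(propan-2-yl)phenyl]pentanoate | COc1cc(C(=O)CCCC(=O)OC2CC(C)CCC2C(C)(C)c2ccccc2)c(OC)c(C(C)C)c1OC | intermediate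
11 | 5-methyl-2-(2-phenylpropan-2-yl)cyclohexyl 5-[2-iodo-3,4,6-trimethoxy-5-(propan-2-yl)phenyl]-5-oxopentanoate | COc1c(I)c(C(=O)CCCC(=O)OC2CC(C)CCC2C(C)(C)c2ccccc2)c(OC)c(C(C)C)c1OC | intermediate
12 | 5-methyl-2-(2-phenylpropan-2-yl)cyclohexyl 5,7,8-trimethoxy-4-oxo-6-(propan-2-yl)-1,2,3,4-tetrahydronaphthalene-1-carboxylate (C1 epimers) | COc1c(OC)c2c(c(OC)c1C(C)C)C(=O)CCC2C(=O)OC3CC(C)CCC3C(C)(C)c3ccccc3 | intermediate
13 | allyl bromide | C=CCBr | starting material
14 | potassium ester enolate of 12 | COc1c(OC)c2c(c(OC)c1C(C)C)C(=O)CCC2=C([O-])OC3CC(C)CCC3C(C)(C)c3ccccc3.[K+] | intermediate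
15 | 5-methyl-2-(2-phenylpropan-2-yl)cyclohexyl (1S)-5,7,8-trimethoxy-4-oxo-1-(prop-2-en-1-yl)-6-(propan-2-yl)-1,2,3,4-tetrahydronaphthalene-1-carboxylate | COc1c(OC)c2c(c(OC)c1C(C)C)C(=O)CC[C@@]2(CC=C)C(=O)OC3CC(C)CCC3C(C)(C)c3ccccc3 | intermediate
16 | trimethylsilyl enol ether of 15 (4-trimethylsilyloxy-1,2-dihydronaphthalene) | COc1c(OC)c2c(c(OC)c1C(C)C)C(O[Si](C)(C)C)=CC[C@@]2(CC=C)C(=O)OC3CC(C)CCC3C(C)(C)c3ccccc3 | intermediate
17 | 5-methyl-2-(2-phenylpropan-2-yl)cyclohexyl (1R)-5,7,8-trimethoxy-4-oxo-1-(prop-2-en-1-yl)-6-(propan-2-yl)-1,4-dihydronaphthalene-1-carboxylate | COc1c(OC)c2c(c(OC)c1C(C)C)C(=O)C=C[C@@]2(CC=C)C(=O)OC3CC(C)CCC3C(C)(C)c3ccccc3 | intermediate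
18 | (4R)-4-(hydroxymethyl)-5,6,8-trimethoxy-4-(prop-2-en-1-yl)-7-(propan-2-yl)-1,4-dihydronaphthalen-1-ol (C1 epimers) | COc1c(OC)c2c(c(OC)c1C(C)C)C(O)C=C[C@@]2(CC=C)CO | intermediate
19 | (4R)-4-(hydroxymethyl)-5,6,8-trimethoxy-4-(prop-2-en-1-yl)-7-(propan-2-yl)naphthalen-1(4H)-one | COc1c(OC)c2c(c(OC)c1C(C)C)C(=O)C=C[C@@]2(CC=C)CO | intermediate
20 | 2-methylbut-3-enoic acid (racemic) | C=CC(C)C(=O)O | starting material
21 | [(1R)-5,7,8-trimethoxy-4-oxo-1-(prop-2-en-1-yl)-6-(propan-2-yl)-1,4-dihydronaphthalen-1-yl]methyl 2-methylbut-3-enoate (epimers at the ester alpha carbon) | COc1c(OC)c2c(c(OC)c1C(C)C)C(=O)C=C[C@@]2(CC=C)COC(=O)C(C)C=C | intermediate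
22 | (1R,4'Z)-5,7,8-trimethoxy-3'-methyl-6-(propan-2-yl)-3',6'-dihydro-4H-spiro[naphthalene-1,7'-oxocine]-2',4(8'H)-dione (C3' epimers) | COc1c(OC)c2c(c(OC)c1C(C)C)C(=O)C=C[C@]23C/C=C\C(C)C(=O)OC3 | intermediate
23 | potassium dienolate of 22 | COc1c(OC)c2c(c(OC)c1C(C)C)C(=O)C=C[C@]23C/C=C\C(C)=C([O-])OC3.[K+] | intermediate
24 | potassium C7 enolate of 25 | COc1c(OC)c2c(c(OC)c1C(C)C)C([O-])=C[C@@H]1[C@]23CC=C[C@]1(C)C(=O)OC3.[K+] | intermediate
25 | (4S,5R,10R)-11,12,14-trimethoxy-7-oxoabieta-2,8,11,13-tetraen-19,20-olide | COc1c(OC)c2c(c(OC)c1C(C)C)C(=O)C[C@@H]1[C@]23CC=C[C@]1(C)C(=O)OC3 | intermediate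
26 | (4S,5R,10R)-11,12,14-trimethoxy-7-oxoabieta-8,11,13-trien-19,20-olide | COc1c(OC)c2c(c(OC)c1C(C)C)C(=O)C[C@@H]1[C@]23CCC[C@]1(C)C(=O)OC3 | intermediate
27 | (4S,5R,10R)-12-methoxy-7,11,14-trioxoabieta-8,12-dien-19,20-olide | COC1=C(C(C)C)C(=O)C2=C(C1=O)[C@]34CCC[C@](C)(C(=O)OC3)[C@@H]4CC2=O | intermediate
28 | (4S,5R,10R)-11,14-dihydroxy-12-methoxy-7-oxoabieta-8,11,13-trien-19,20-olide | COc1c(O)c2c(c(O)c1C(C)C)C(=O)C[C@@H]1[C@]23CCC[C@]1(C)C(=O)OC3 | target

## Step count and least certain steps

Total: 16 steps. Longest linear sequence: 15 steps (steps 1, 2 and 4 to 16; step 3 prepares 8).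

**Step 13 (key step).** Two things may go wrong.
- Facial discrimination at C5 may be poor. The C1–C2=C3 bridge and the C20–O–C19 bridge are nearly the same size, so addition on the face that carries C1 (leading to the cis A/B epimer) can compete, and thermodynamic equilibration may not separate the two clearly.
- The closure may be slow, because both tethers hold C4 near the plane of the enone. That leaves time for alcoholysis of the strained lactone or for intermolecular addition.

Fallback: invert the order of ring formation, setting out from 21. Treatment of 21 with KOt-Bu (cat.) in THF/t-BuOH lets the acyclic ester dienolate add to C5 through the single C20–O–C19 tether. This ordinary 6-exo Michael addition can only give the cis-fused δ-lactone, that is, C4 delivered on the face bearing C20 and H-5 trans to C20. The product is the seco-diene lactone with a vinyl group on C4 and the allyl group on C10 F1. Of its C4 epimers only the one with vinyl syn to allyl can close, and the reversible addition should feed it. Ring-closing metathesis of F1 with RuCl2(=CHPh)(H2IMes)(PCy3) in CH2Cl2 at 40 °C closes the six-membered ring A and returns to the route at 25.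

**Step 12.** Intermolecular metathesis may outrun closure of the strained eight-membered lactone, since the ester prefers its extended conformation. Ruthenium hydride species may also move the β,γ-double bond.

Fallback: make C2=C3 by olefination and close the ring at the ester, setting out from 19. Oxidative cleavage of the terminal alkene (OsO4 cat., NaIO4, 2,6-lutidine, dioxane/H2O) spares the electron-poor enone and gives the spiro lactol (5-hydroxy-tetrahydrofuran formed by C20–OH and the C2 aldehyde) F2. A cis-selective Wittig reaction of F2 with the ylide from (2-carboxypropyl)triphenylphosphonium bromide and NaN(SiMe3)2 in THF gives the (Z)-β,γ-unsaturated hydroxy acid F3. Lactonisation of F3 with 2-methyl-6-nitrobenzoic anhydride and DMAP under high dilution returns to the route at 22.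

**Step 6.** The more acidic ketone may sequester base and catalyst, so that the ester enolate never reaches a useful concentration. Protodeiodination at the doubly ortho-substituted aryl–palladium intermediate is the other likely loss.

Fallback: use a malonate, which needs only a weak base, setting out from 5.
- Friedel–Crafts acylation of 5 with 3-chloropropanoyl chloride (SnCl4, CH2Cl2) gives 3-chloro-1-[2,4,5-trimethoxy-3-(propan-2-yl)phenyl]propan-1-one F4.
- Methyl malonyl chloride and 7 (pyridine) give methyl 8-phenylmenthyl malonate F5.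
- K2CO3 in acetone converts F4 into the aryl vinyl ketone, which takes up F5 to give the Michael adduct F6.
- Iodination as in step 5 gives the aryl iodide F7.
- Palladium-catalysed arylation of the malonate (Pd(dba)2, P(t-Bu)3, K3PO4, toluene, 70 °C) closes ring B to the 1,1-diester tetralone F8.
- Krapcho demethoxycarbonylation of F8 (LiCl, wet DMSO, 150 °C) removes the methyl ester only and returns to the route at 12.

**Step 7.** Facial shielding by the auxiliary may be weak, and the two C10 epimers may not separate cleanly.

Fallback: resolve at the first free hydroxyl group, setting out from 12. Allylation as in step 7 without separation gives 15 together with its C10 epimer F9. Steps 8 to 10 carried out on the mixture give the epimeric enone ester F10 beside 17, then the enantiomeric diol F11 beside 18, then the enantiomeric alcohol F12 beside 19. Acylation with (1S)-camphanic chloride (pyridine, DMAP) gives the camphanate of 19 F13 and the camphanate of its enantiomer F14. These are separated by crystallisation or chromatography. Methanolysis of F13 (K2CO3, MeOH) returns to the route at 19.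

## Further compounds

F1 | step 13 | seco-diene δ-lactone, ring A of 25 open between C2 and C3 (C4 vinyl and methyl, C10 allyl) | COc1c(OC)c2c(c(OC)c1C(C)C)C(=O)C[C@@H]1[C@@]2(CC=C)COC(=O)[C@@]1(C)C=C
F2 | step 12 | spiro lactol from 19 (anomers) | COc1c(OC)c2c(c(OC)c1C(C)C)C(=O)C=C[C@]23CC(O)OC3
F3 | step 12 | (Z)-5-[(1R)-1-(hydroxymethyl)-5,7,8-trimethoxy-4-oxo-6-(propan-2-yl)-1,4-dihydronaphthalen-1-yl]-2-methylpent-3-enoic acid (C2 epimers) | COc1c(OC)c2c(c(OC)c1C(C)C)C(=O)C=C[C@@]2(C/C=C\C(C)C(=O)O)CO
F4 | step 6 | 3-chloro-1-[2,4,5-trimethoxy-3-(propan-2-yl)phenyl]propan-1-one | COc1cc(C(=O)CCCl)c(OC)c(C(C)C)c1OC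
F5 | step 6 | methyl 5-methyl-2-(2-phenylpropan-2-yl)cyclohexyl malonate | COC(=O)CC(=O)OC1CC(C)CCC1C(C)(C)c1ccccc1
F6 | step 6 | methyl 8-phenylmenthyl 2-{3-oxo-3-[2,4,5-trimethoxy-3-(propan-2-yl)phenyl]propyl}malonate | COC(=O)C(CCC(=O)c1cc(OC)c(OC)c(C(C)C)c1OC)C(=O)OC1CC(C)CCC1C(C)(C)c1ccccc1
F7 | step 6 | methyl 8-phenylmenthyl 2-{3-[2-iodo-3,4,6-trimethoxy-5-(propan-2-yl)phenyl]-3-oxopropyl}malonate | COC(=O)C(CCC(=O)c1c(I)c(OC)c(OC)c(C(C)C)c1OC)C(=O)OC1CC(C)CCC1C(C)(C)c1ccccc1
F8 | step 6 | 1-methyl 1-(8-phenylmenthyl) 5,7,8-trimethoxy-4-oxo-6-(propan-2-yl)-3,4-dihydronaphthalene-1,1(2H)-dicarboxylate | COc1c(OC)c2c(c(OC)c1C(C)C)C(=O)CCC2(C(=O)OC)C(=O)OC3CC(C)CCC3C(C)(C)c3ccccc3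
F9 | step 7 | (1R) epimer of 15 | COc1c(OC)c2c(c(OC)c1C(C)C)C(=O)CC[C@]2(CC=C)C(=O)OC3CC(C)CCC3C(C)(C)c3ccccc3
F10 | step 7 | (1S) epimer of 17 | COc1c(OC)c2c(c(OC)c1C(C)C)C(=O)C=C[C@]2(CC=C)C(=O)OC3CC(C)CCC3C(C)(C)c3ccccc3
F11 | step 7 | (4S) enantiomer of 18 (C1 epimers) | COc1c(OC)c2c(c(OC)c1C(C)C)C(O)C=C[C@]2(CC=C)CO
F12 | step 7 | (4S) enantiomer of 19 | COc1c(OC)c2c(c(OC)c1C(C)C)C(=O)C=C[C@]2(CC=C)CO
F13 | step 7 | (1S,4R)-camphanate of 19 | COc1c(OC)c2c(c(OC)c1C(C)C)C(=O)C=C[C@@]2(CC=C)COC(=O)[C@@]34CC[C@@](C)(C(=O)O3)C4(C)C
F14 | step 7 | (1S,4R)-camphanate of F12 | COc1c(OC)c2c(c(OC)c1C(C)C)C(=O)C=C[C@]2(CC=C)COC(=O)[C@@]34CC[C@@](C)(C(=O)O3)C4(C)C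
A1 | alternative 1 | tricyclic hydroquinone with C5=C6 alkene, C20 silyl ether and C4 geminal diester | COc1c(O)c2c(c(O)c1C(C)C)CC=C1[C@]2(CO[Si](C)(C)C(C)(C)C)CCCC1(C(=O)OC)C(=O)OC
A2 | alternative 1 | 2-methoxy-3-(propan-2-yl)-1,4-benzoquinone | COC1=C(C(C)C)C(=O)C=CC1=O
A3 | alternative 1 | dimethyl 3-{[tert-butyl(dimethyl)silyl]oxymethyl}-2-ethenylcyclohex-2-ene-1,1-dicarboxylate | C=CC1=C(CO[Si](C)(C)C(C)(C)C)CCCC1(C(=O)OC)C(=O)OC
A4 | alternative 2 | 7-silyloxy-11,12,14-trimethoxyabieta-1,8,11,13-tetraen-19,20-olide | COc1c(OC)c2c(c(OC)c1C(C)C)[C@H](O[Si](C)(C)C(C)(C)C)C[C@@H]1[C@]23C=CC[C@]1(C)C(=O)OC3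
A5 | alternative 2 | benzo-fused ten-membered lactone with (Z)-C4=C5 enoate and exocyclic C10=C1–C2=C3 diene | COc1c(OC)c2c(c(OC)c1C(C)C)[C@H](O[Si](C)(C)C(C)(C)C)C/C=C(/C)C(=O)OC/C2=C\C=C
A6 | alternative 3 | 11-benzyloxy-12-methoxy-7-oxoabieta-8,11,13-trien-19,20-olide | COc1c(OCc3ccccc3)c2c(cc1C(C)C)C(=O)C[C@@H]1[C@]23CCC[C@]1(C)C(=O)OC3
A7 | alternative 3 | bicyclic lactone carrying at C10 a 5-benzyloxy-4-methoxy-3-(propan-2-yl)-2-pyron-6-yl group and at C5 a 2-oxobut-3-ynyl chain | C#CC(=O)C[C@@H]1[C@@]2(C3=C(OCc4ccccc4)C(OC)=C(C(C)C)C(=O)O3)CCC[C@]1(C)C(=O)OC2
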